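**Retrosynthetic overview**
- The only ring to build is the oxirane. It is closed last, by enantioselective oxygen-atom transfer to the C8=C9 alkene of the fully acylated 8,9-dehydro precursor, the same O-insertion a monooxygenase is presumed to perform in the plant; this step also sets the single stereocentre.
- The alkene diester comes from double acylation (phenol O and C10–OH) of the dehydrothymol diol with isovaleric anhydride.
- The C10–OH comes from allylic C–H hydroxylation of the isopropenyl group of 7-oxo-8,9-dehydrothymol, mirroring the presumed C10 hydroxylation.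
- The isopropenyl arene comes from Suzuki–Miyaura coupling of 4-bromo-3-hydroxybenzaldehyde with isopropenylboronic acid pinacol ester.
- Ring order: benzene ring purchased, then the oxirane in the final step.

Atom labels (thymol numbering): C7 = formyl carbon, C8 = side-chain carbon on the ring, C9 = its CH2 (oxirane CH2 in the target), C10 = the acyloxymethyl carbon.

The iron complex with the amino acid has to deliver oxygen to the Si face of C8, which gives the (R)-epoxide; the enantiomer of the matched pair that does so is chosen by trial (chiral HPLC, optical rotation against the natural product).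

Abbreviations for step 4: OTf = CF3SO3; Me2N-PDP = C2-symmetric 1,1′-bis{[4-(dimethylamino)pyridin-2-yl]methyl}-2,2′-bipyrrolidine.

**Step 1**
Reactants: 1 4-bromo-3-hydroxybenzaldehyde; 2 2-isopropenyl-4,4,5,5-tetramethyl-1,3,2-dioxaborolane (isopropenylboronic acid pinacol ester)
Product: 3 3-hydroxy-4-(prop-1-en-2-yl)benzaldehyde
Conditions: Pd(dppf)Cl2 (3 mol%), K2CO3 (3 equiv), 1,4-dioxane/H2O 4:1, 85 °C; work-up at pH 5
Reagents that add atoms: isopropenylboronic acid pinacol ester (compound 2), CC(=C)B1OC(C)(C)C(C)(C)O1
Why: Suzuki–Miyaura coupling, in which zerovalent palladium inserts into the C–Br bond activated by the para-formyl group, the boronate transmetalates under carbonate and reductive elimination gives the isopropenyl arene, the phenol being carried as its phenoxide; no stereocentre is formed.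

**Step 2**
Reactants: 3 3-hydroxy-4-(prop-1-en-2-yl)benzaldehyde
Product: 6 3-hydroxy-4-(3-hydroxyprop-1-en-2-yl)benzaldehyde, via allylic seleninic acid 4 (not isolated), via allyl selenoxylate ester 5 (not isolated)
Conditions: SeO2 (20 mol%), t-BuOOH (5.5 M in decane, 2.5 equiv), CH2Cl2, 0 to 23 °C; stop near 80% conversion, Na2S2O3 quench
Reagents that add atoms: selenium dioxide, O=[Se]=O (hands its oxygen to C10); tert-butyl hydroperoxide, CC(C)(C)OO (restores the selenium dioxide and is the net oxygen source)
Why: Selenium dioxide allylic hydroxylation, in which an ene reaction at the terminal CH2 gives seleninic acid 4, a [2,3]-sigmatropic shift returns the double bond to C8=C9 while placing oxygen on the former methyl carbon (ester 5), and hydrolysis releases alcohol 6 while the hydroperoxide reoxidises selenium; the methyl group is the only allylic position and no stereocentre is formed.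

**Step 3**
Reactants: 6 3-hydroxy-4-(3-hydroxyprop-1-en-2-yl)benzaldehyde; 7 3-methylbutanoic anhydride (isovaleric anhydride)
Product: 8 2-[4-formyl-2-(3-methylbutanoyloxy)phenyl]prop-2-en-1-yl 3-methylbutanoate
Conditions: 7 (2.6 equiv), DMAP (10 mol%), pyridine, 0 to 23 °C
Reagents that add atoms: 3-methylbutanoic anhydride (compound 7), CC(C)CC(=O)OC(=O)CC(C)C
Why: DMAP-catalysed acyl transfer, in which the N-acylpyridinium ion formed from 7 esterifies both the phenol and the primary allylic alcohol while aldehyde and alkene are untouched; no stereocentre is formed.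

**Step 4**
Reactants: 8 2-[4-formyl-2-(3-methylbutanoyloxy)phenyl]prop-2-en-1-yl 3-methylbutanoate
Product: 9 [(2R)-2-[4-formyl-2-(3-methylbutanoyloxy)phenyl]oxiran-2-yl]methyl 3-methylbutanoate
Conditions: [Fe(OTf)2(Me2N-PDP)] (3 mol%, the antipode that furnishes 9), N-(1,8-naphthaloyl)isoleucine (5 mol%, matched enantiomer), 30% aq. H2O2 (2.0 equiv, syringe pump, 40 min), MeCN, −30 °C; NaHCO3/Na2S2O3 quench, Et3N-deactivated silica
Reagents that add atoms: hydrogen peroxide, OO
Why: Proposed new method: bioinspired non-heme iron asymmetric epoxidation applied to an α-(acyloxymethyl)styrene carrying a free aldehyde, in which the amino acid carboxylate bound to iron assists heterolysis of the coordinated hydroperoxide to an electrophilic pentavalent iron-oxo carboxylate that transfers its oxygen atom in one concerted step to the only alkene, the chiral pocket of bipyrrolidine ligand and amino acid distinguishing the aryl from the acyloxymethyl substituent so that oxygen adds to the Si face of C8 (priorities CH2O-acyl > aryl > =CH2) and sets the (R) quaternary centre, while the electron-poor formyl C–H and the two isovaleryl methine C–H bonds (each β to an ester carbonyl) should react far more slowly at −30 °C with 2 equiv of oxidant; the closest known reaction type is the iron-catalysed epoxidation of α-alkylstyrenes with aqueous hydrogen peroxide and an N-protected amino acid co-ligand, which is highly enantioselective.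

**Compound list**
1 | 4-bromo-3-hydroxybenzaldehyde | O=Cc1ccc(Br)c(O)c1 | starting material
2 | 2-isopropenyl-4,4,5,5-tetramethyl-1,3,2-dioxaborolane | CC(=C)B1OC(C)(C)C(C)(C)O1 | starting material
3 | 3-hydroxy-4-(prop-1-en-2-yl)benzaldehyde | CC(=C)c1ccc(C=O)cc1O | intermediate
4 | 2-(4-formyl-2-hydroxyphenyl)prop-2-ene-1-seleninic acid | C=C(C[Se](=O)O)c1ccc(C=O)cc1O | intermediate
5 | 2-(4-formyl-2-hydroxyphenyl)prop-2-en-1-yl hydrogen selenoxylate (ArC(=CH2)CH2O–Se–OH, divalent selenium) | C=C(CO[Se]O)c1ccc(C=O)cc1O | intermediate
6 | 3-hydroxy-4-(3-hydroxyprop-1-en-2-yl)benzaldehyde | C=C(CO)c1ccc(C=O)cc1O | intermediate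
7 | 3-methylbutanoic anhydride | CC(C)CC(=O)OC(=O)CC(C)C | starting material
8 | 2-[4-formyl-2-(3-methylbutanoyloxy)phenyl]prop-2-en-1-yl 3-methylbutanoate | CC(C)CC(=O)OCC(=C)c1ccc(C=O)cc1OC(=O)CC(C)C | intermediate
9 | [(2R)-2-[4-formyl-2-(3-methylbutanoyloxy)phenyl]oxiran-2-yl]methyl 3-methylbutanoate | CC(C)CC(=O)OC[C@@]1(c2ccc(C=O)cc2OC(=O)CC(C)C)CO1 | target

**Totals**
Total steps: 4. Longest linear sequence: 4 (1 → 3 → 6 → 8 → 9).

**Steps most likely to fail**

Step 4 (most at risk). The enantioselectivity is untested on an ortho-substituted, electron-poor α-substituted styrene. The formyl group may be oxidised, and the 2-aryl oxirane may open or rearrange on acidic contact. The fallback replaces catalyst-controlled epoxidation of the ester by hydroxyl-directed epoxidation. It sets out from 6. Phenoxide-selective acylation (7 1.1 equiv, 1 M aq. NaOH, CH2Cl2, Bu4NHSO4 cat., 0 °C) gives 5-formyl-2-(3-hydroxyprop-1-en-2-yl)phenyl 3-methylbutanoate F1. Sharpless asymmetric epoxidation (Ti(OiPr)4 10 mol%, L-(+)-diethyl tartrate 12 mol%, t-BuOOH, 4 Å sieves, CH2Cl2, −20 °C) gives 5-formyl-2-[(2S)-2-(hydroxymethyl)oxiran-2-yl]phenyl 3-methylbutanoate F2. The tartrate delivers oxygen to the same face as in the conversion of methallyl alcohol to (S)-2-methylglycidol. Acylation of F2 with 7 (DMAP, pyridine, 0 °C) comes back to the route at 9. The descriptor changes from S to R only because the acylated CH2O arm then outranks the ring CH2; the geometry is unchanged.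

Step 2. Over-oxidation to the 2-arylacrolein, attack of selenium reagents on the free phenol, and acid-induced cyclisation of 6 to benzofuran-type products are all possible. The fallback brings the C10 oxygen in by C–C coupling instead of C–H oxidation. It sets out from 1, which is coupled under the step 1 conditions with 2-(4,4,5,5-tetramethyl-1,3,2-dioxaborolan-2-yl)prop-2-en-1-ol F3. F3 is made from propargyl alcohol and bis(pinacolato)diboron by α-selective copper-catalysed protoboration ((SIMes)CuCl 5 mol%, SIMes = 1,3-dimesitylimidazolidin-2-ylidene, NaOt-Bu, MeOH, THF, 0 °C). The coupling comes back to the route at 6.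

Step 1. The phenoxide may slow oxidative addition, boronate 2 may protodeboronate or polymerise, and the o-isopropenylphenol 3 is acid-sensitive. The fallback masks the phenol as the ester it finally carries and introduces the C10 oxygen by halide displacement. It sets out from 1. Acylation with 7 (DMAP, pyridine) gives 2-bromo-5-formylphenyl 3-methylbutanoate F4. Anhydrous Suzuki–Miyaura coupling with 2 (Pd(OAc)2 2 mol%, SPhos 4 mol%, K3PO4, toluene, 80 °C) gives 5-formyl-2-(prop-1-en-2-yl)phenyl 3-methylbutanoate F5. Ene-type allylic bromination (NBS, TsOH·H2O 10 mol%, THF, 65 °C) gives 2-(3-bromoprop-1-en-2-yl)-5-formylphenyl 3-methylbutanoate F6. Displacement with caesium 3-methylbutanoate (isovaleric acid, Cs2CO3, DMF, 23 °C) comes back to the route at 8.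

**Further compounds**
F1 | step 4 | 5-formyl-2-(3-hydroxyprop-1-en-2-yl)phenyl 3-methylbutanoate | C=C(CO)c1ccc(C=O)cc1OC(=O)CC(C)C
F2 | step 4 | 5-formyl-2-[(2S)-2-(hydroxymethyl)oxiran-2-yl]phenyl 3-methylbutanoate | OC[C@@]1(c2ccc(C=O)cc2OC(=O)CC(C)C)CO1
F3 | step 2 | 2-(4,4,5,5-tetramethyl-1,3,2-dioxaborolan-2-yl)prop-2-en-1-ol | C=C(CO)B1OC(C)(C)C(C)(C)O1
F4 | step 1 | 2-bromo-5-formylphenyl 3-methylbutanoate | CC(C)CC(=O)Oc1cc(C=O)ccc1Br
F5 | step 1 | 5-formyl-2-(prop-1-en-2-yl)phenyl 3-methylbutanoate | CC(=C)c1ccc(C=O)cc1OC(=O)CC(C)C
F6 | step 1 | 2-(3-bromoprop-1-en-2-yl)-5-formylphenyl 3-methylbutanoate | C=C(CBr)c1ccc(C=O)cc1OC(=O)CC(C)C
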